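## Structural features

Conneotricone (23) is a depsidone: two benzene rings are joined by a diaryl ether oxygen and by an ester, and these two links close a seven-membered dibenzo-1,4-dioxepinone. Ring A (C1 methyl, C2 hydrogen, C3 hydroxyl, C4 carboxyl, C5 ether oxygen, C6 lactone carbonyl) is a salicylic acid. Ring B (C1' lactone oxygen, C2' hydroxymethyl, C3' hydroxyl, C4' phthalide carbonyl, C5' phthalide methylene, C6' ether oxygen) is hexasubstituted and carries a fused five-membered lactone. There is no stereocentre, so the problem is purely one of regiochemistry on two crowded arenes. The fragile points are the aryl ester of the seven-membered lactone (opened by bases and nucleophiles), the C2' hydroxymethyl group between two oxygen-bearing carbons (ionisation to an ortho-quinone methide, ether formation with alcohols, over-reduction) and the free salicylic acid. The real difficulty is the ether oxygen flanked by two substituents on each ring, the six different substituents of ring B in fixed order, and the need to tell apart the C4 and C6 carboxyl groups, which both sit next to the ether oxygen. Ring B has the oxygen pattern of a folded polyketide: C4' bears the carboxyl carbon, C3' and C1' bear oxygen, and C6' lies where the methylene between two chain ketones would be. The key step uses this by joining C4' (the alpha-carbon of a 1,3-dioxin-4-one that masks the C4' carboxyl and the C3' oxygen) to C5' (a terminal ketone carbon) in an aldol condensation, with the ring A aryloxy group already on the C6' methine.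

## Logic of the disconnections

23 to 21. The four O–benzyl bonds and the acetal C–O bonds are cut last; in the same operation the phthalide C(=O)–O bond forms from the freed C5' hydroxymethyl group and the dioxinone carbonyl. One Lewis acid step therefore turns fully protected 21 into 23, and the phthalide needs no step of its own. 21 has no free hydroxyl or carboxyl group and is much easier to handle. The forward step must remove the benzyl groups at the unsubstituted benzyl carbons and spare the seven-membered lactone and the C2' benzylic C–O bond.

21 to 20 to 18. The ester bond between the C6 carbonyl and the C1' oxygen is cut next. It is the most base-sensitive bond and so is made after all carbanion chemistry. In 18 the C1' hydroxyl is the only free phenol and the C6 carboxyl the only tert-butyl ester, so ring closure has one possible outcome even though C4 also carries a carboxyl next to the ether oxygen. The forward steps must free the C6 acid without ionising the C2' benzylic ether beside the free phenol, and must activate a di-ortho-substituted acid.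

18 to 16. The C4'–C5' bond of ring B is cut. This turns a hexasubstituted benzene into an open chain whose six substituents are placed by ordinary carbonyl chemistry, and it leaves the C1' oxygen as the single free phenol. The forward aldol must be faster than loss of benzyloxide from the gamma-carbon and than attack of chain enolates on the ring A esters.

16 to 7 and 15. The bond between the ether oxygen and C6' is cut. At this stage C6' is an sp3 carbon between two ketones, so the crowded diaryl ether is made as an alkyl aryl ether by insertion of a carbenoid into the phenol O–H bond of 15, and the route becomes convergent. The forward step requires that capture by a hindered, doubly hydrogen-bonded phenol beats reactions of the carbenoid with its own benzyl ethers.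

7 to 6, then 6 to 3 and 5, and 5 to 4. The C=N2 bond is cut, then the bond between the chain methylene and the benzyloxyacetyl carbonyl, then the amide C–N bond of 5. Diazo transfer must outrun ring closure of 6, and the dianion of 3 must be acylated once, at its methyl terminus.

3 to 2 to 1. The two C–C bonds at the gamma-carbon (to the acetyl group and to the benzyloxymethyl group) are cut, which leads to a commercial dioxinone. Both forward steps rely on gamma-selective reaction of the extended enolate, and the second must avoid loss of benzyloxide.

15 to 14 to 13 to 11, then 11 to 10 to 9 to 8. The benzyl ester C–O bond, the C4–formyl C–C bond, the tert-butyl ester C–O bond and the benzyl ether C–O bond are cut in turn. The two carboxyl groups of ring A enter at different times and so are differentiated without any selective reaction: C6 comes from the aldehyde of 8, C4 from a formyl group introduced later. The forward route needs selective benzylation of the hydroxyl para to the aldehyde, and formylation at the single free position ortho to the remaining phenol.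

## Other disconnections considered

Alternative 1: The cut is at the C5–O ether bond and the C4–CO2H bond of ring A. In the forward sense CsF would release an aryne from silyl triflate A3. The caesium phenoxide of the finished ring B phthalide A2 would add to the aryne carbon far from the methoxy group, and carbon dioxide would trap the aryl anion next to methoxy to give acid A1.
- In favour: the crowded ether is made under mild, metal-free conditions, the methoxy group steers the regiochemistry, and one C–O and one C–C bond form together. For the ether bond itself this route is the better one, since it needs no diazo compound and no carbenoid.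
- Against: A2 is a hexasubstituted benzene that must first be assembled by stepwise aromatic substitution. A1 still has hydrogen at C6, so the lactone carbonyl carbon must be introduced afterwards between the ether oxygen and the methyl group. Carbon dioxide may divert the hindered phenoxide to its carbonate, the aryl anion may be protonated, and a methyl ether must be cleaved at the end.
- Comparison: in structure it solves the ether and leaves ring B and C6 open, whereas the chosen plan solves ring B and the ether together. In mechanism both rest on polar, well-understood events. In step count its key step forms two bonds against one, but the separate synthesis of A2 and the late C6 carboxylation should make the whole route longer.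

Alternative 2: The cut removes both lactone carbonyl carbons (the C4'–C(=O) and C6–C(=O) bonds and the two ester C–O bonds). Forward, Pd(OAc)2 with Xantphos under carbon monoxide would act on diaryl ether A5. Zerovalent palladium inserts into the ring B iodide and the ring A bromide, carbon monoxide inserts, and the acylpalladium species are taken up by the neighbouring hydroxymethyl group and by the C1' phenol to give A4.
- In favour: four bonds and two rings form in one step, the phthalide-forming half is dependable, and A4 is one debenzylation from 23. Ring A needs no differentiated pair of esters, which is a point on which this plan is better; the endgame is equal.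
- Against: the hard part, the tetra-ortho-substituted ether with six substituents on ring B, is moved into A5 and not solved. The ring A bromide lies between methyl and aryloxy and should be slow in oxidative addition. Acylation of a phenol by acylpalladium to a seven-membered aryl ester is far less secure than alkoxycarbonylation, and intermolecular esterification or reduction of the halides can compete.
- Comparison: in structure it closes both lactones late but rests on two fully substituted haloarenes. In mechanism it is catalytic organometallic chemistry against base-mediated carbonyl chemistry, each with one uncertain event. In step economy its key step is better in bonds per step, but the route as a whole is not expected to be shorter.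

Alternative 3: The cut opens ring A at C3–C4 and C1–C6. Forward, Cs2CO3 or DBU would deprotonate benzodioxepinone A7; its exocyclic carbon adds to the ethoxy-bearing carbon of ynone A8, and the lactone alpha-carbon then condenses with the ketone to give A6.
- In favour: the ether oxygen and the seven-membered lactone exist before ring A, so no hindered ether synthesis, no ester differentiation and no lactonisation step are needed; on these three points it is better. Like the chosen plan it makes an arene from an acyclic carbonyl precursor, so the two are equal in concept, and it forms two ring bonds in the step.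
- Against: ring B with all six substituents must first be made as a catechol and tied into the sensitive lactone. An aryl ester with acidic alpha-hydrogens can expel phenoxide to a ketene under the very base the annulation needs. The ambident anion can react at the wrong carbon, and the ethyl ether must be cleaved with the benzyl groups.
- Comparison: in structure it hands the hexasubstitution problem of ring B to classical arene chemistry, whereas the chosen plan builds that ring. In mechanism the aldol aromatisation of the chosen plan has closer precedent than a Michael–aldol annulation on a lactone-tethered glutaconate. In step economy it is shorter after the key step and probably longer before it.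

Key step: step 13

Remark on the chemistry: 23 has no stereocentre; 3, 6, 7, 16 and 17 have labile centres next to carbonyl groups and are carried as mixtures of stereoisomers and enol forms. The atom mapping of 16 and 18 onto 23 was checked position by position and needed no correction. Benzyl ethers are kept on both hydroxymethyl carbons because benzyloxide is the poorest available leaving group at the gamma-position, and the C6 tert-butyl ester is inert to the chain enolates. The tert-butyl ester is later removed with a silyl triflate rather than a protic acid.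

Step 1
Reactants: 1 2,2,6-trimethyl-4H-1,3-dioxin-4-one
Product: 2 6-[2-(benzyloxy)ethyl]-2,2-dimethyl-4H-1,3-dioxin-4-one
Conditions: LiN(iPr)2, THF, −78 °C; BnOCH2Cl, DMPU, −78 to −40 °C
Reagents that add atoms: benzyl chloromethyl ether, ClCOCc1ccccc1
Why: Deprotonation of the C6 methyl group gives the extended enolate, which the reactive alpha-chloro ether should alkylate at the gamma-carbon (vinylogous enolate alkylation); low temperature and one equivalent of base limit O-alkylation and double alkylation.

Step 2
Reactants: 2 6-[2-(benzyloxy)ethyl]-2,2-dimethyl-4H-1,3-dioxin-4-one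
Product: 3 6-[1-(benzyloxy)-3-oxobutan-2-yl]-2,2-dimethyl-4H-1,3-dioxin-4-one
Conditions: LiN(SiMe3)2 (1 equiv), THF, −78 °C; AcCl (0.5 equiv), −78 °C; aq. NH4Cl
Reagents that add atoms: acetyl chloride, CC(Cl)=O
Why: Gamma-C-acylation of the dioxinone enolate by the acid chloride (Claisen-type acylation); the second half of the enolate takes the acidic proton of the product and that half of 2 is recovered, and the enolate is kept at −78 °C so that benzyloxide is not expelled.

Step 3
Reactants: 4 benzyloxyacetyl chloride
Product: 5 2-(benzyloxy)-N-methoxy-N-methylacetamide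
Conditions: MeNH(OMe)·HCl, K2CO3, CH2Cl2/H2O, 0 °C
Reagents that add atoms: N,O-dimethylhydroxylamine hydrochloride, CNOC.Cl
Why: Schotten–Baumann acylation gives the Weinreb amide, an acyl donor that adds only once to an enolate.

Step 4
Reactants: 3 6-[1-(benzyloxy)-3-oxobutan-2-yl]-2,2-dimethyl-4H-1,3-dioxin-4-one; 5 2-(benzyloxy)-N-methoxy-N-methylacetamide
Product: 6 6-[1,6-bis(benzyloxy)-3,5-dioxohexan-2-yl]-2,2-dimethyl-4H-1,3-dioxin-4-one
Conditions: LiN(iPr)2 (2.2 equiv), THF, −78 °C; then 5, −78 to −40 °C; cold aq. NH4Cl
Reagents that add atoms: none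
Why: Two equivalents of base deprotonate first the doubly activated methine and then the methyl group, and the more basic methyl terminus attacks the Weinreb amide (crossed Claisen condensation of a dianion); the chelated tetrahedral adduct prevents a second addition, and the diketone appears only on the cold quench.

Step 5
Reactants: 6 6-[1,6-bis(benzyloxy)-3,5-dioxohexan-2-yl]-2,2-dimethyl-4H-1,3-dioxin-4-one
Product: 7 6-[1,6-bis(benzyloxy)-4-diazo-3,5-dioxohexan-2-yl]-2,2-dimethyl-4H-1,3-dioxin-4-one
Conditions: 4-AcNHC6H4SO2N3, Et3N, MeCN, 0 °C, short reaction time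
Reagents that add atoms: 4-acetamidobenzenesulfonyl azide, CC(=O)Nc1ccc(cc1)S(=O)(=O)N=[N+]=[N-]
Why: Regitz diazo transfer to the most acidic site, the methylene between the two ketones; its enolate forms and reacts faster than the gamma-anion needed for ring closure, so 7 should form before aromatisation of 6 sets in.

Step 6
Reactants: 8 2,4-dihydroxy-6-methylbenzaldehyde
Product: 9 4-(benzyloxy)-2-hydroxy-6-methylbenzaldehyde
Conditions: BnBr, NaHCO3, KI (cat.), MeCN, 70 °C
Reagents that add atoms: benzyl bromide, BrCc1ccccc1
Why: Williamson etherification; the 2-hydroxyl is held in a hydrogen bond to the formyl group and is less acidic, so the weak base should alkylate the 4-hydroxyl only.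

Step 7
Reactants: 9 4-(benzyloxy)-2-hydroxy-6-methylbenzaldehyde
Product: 10 4-(benzyloxy)-2-hydroxy-6-methylbenzoic acid
Conditions: NaClO2, NaH2PO4, 2-methyl-2-butene, t-BuOH/H2O, 0 °C to rt
Reagents that add atoms: sodium chlorite, [Na+].[O-]Cl=O
Why: Pinnick oxidation of the aldehyde; excess 2-methyl-2-butene removes hypochlorous acid before it can chlorinate the electron-rich ring.

Step 8
Reactants: 10 4-(benzyloxy)-2-hydroxy-6-methylbenzoic acid
Product: 11 tert-butyl 4-(benzyloxy)-2-hydroxy-6-methylbenzoate
Conditions: Me2NCH(Ot-Bu)2, toluene, 80 °C
Reagents that add atoms: N,N-dimethylformamide di-tert-butyl acetal, CN(C)C(OC(C)(C)C)OC(C)(C)C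
Why: The acid protonates the formamide acetal and the carboxylate collects the tert-butyl group (esterification with a formamide acetal); this does not require attack at the hindered carboxyl carbon and leaves the hydrogen-bonded phenol free.

Step 9
Reactants: 11 tert-butyl 4-(benzyloxy)-2-hydroxy-6-methylbenzoate
Product: 13 tert-butyl 4-(benzyloxy)-3-formyl-2-hydroxy-6-methylbenzoate, via hydroxymethyl phenol 12 (not isolated)
Conditions: MgCl2, Et3N, (CH2O)n, MeCN, reflux
Reagents that add atoms: paraformaldehyde (as formaldehyde), C=O
Why: Magnesium phenoxide-directed ortho-formylation (Casiraghi–Skattebøl) delivers formaldehyde only to a carbon ortho to the phenol, and C3 is the only free one; a second formaldehyde oxidises 12 by hydride transfer.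

Step 10
Reactants: 13 tert-butyl 4-(benzyloxy)-3-formyl-2-hydroxy-6-methylbenzoate
Product: 14 6-(benzyloxy)-3-(tert-butoxycarbonyl)-2-hydroxy-4-methylbenzoic acid
Conditions: NaClO2, NaH2PO4, 2-methyl-2-butene, t-BuOH/THF/H2O, rt
Reagents that add atoms: sodium chlorite, [Na+].[O-]Cl=O
Why: Pinnick oxidation again; the buffered medium leaves the tert-butyl ester and the benzyl ether intact.

Step 11
Reactants: 14 6-(benzyloxy)-3-(tert-butoxycarbonyl)-2-hydroxy-4-methylbenzoic acid
Product: 15 3-benzyl 1-tert-butyl 4-(benzyloxy)-2-hydroxy-6-methylbenzene-1,3-dicarboxylate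
Conditions: BnBr, KHCO3, DMF, rt
Reagents that add atoms: benzyl bromide, BrCc1ccccc1
Why: SN2 alkylation of the carboxylate; with hydrogen carbonate as base the phenol, which is hydrogen-bonded to both ester carbonyls and shielded on both sides, should not compete.

Step 12
Reactants: 7 6-[1,6-bis(benzyloxy)-4-diazo-3,5-dioxohexan-2-yl]-2,2-dimethyl-4H-1,3-dioxin-4-one; 15 3-benzyl 1-tert-butyl 4-(benzyloxy)-2-hydroxy-6-methylbenzene-1,3-dicarboxylate
Product: 16 3-benzyl 1-tert-butyl 4-(benzyloxy)-2-{[1,6-bis(benzyloxy)-2-(2,2-dimethyl-4-oxo-4H-1,3-dioxin-6-yl)-3,5-dioxohexan-4-yl]oxy}-6-methylbenzene-1,3-dicarboxylate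
Conditions: Rh2(OAc)4 (2 mol %), 15 (1.5 equiv), ClCH2CH2Cl, 70 °C, 7 added slowly; short silica pad, used at once
Reagents that add atoms: none
Why: Rh2(OAc)4 turns 7 into an electrophilic divalent-rhodium carbenoid between two ketones; the phenol oxygen of 15 adds and proton transfer gives the ether (carbenoid O–H insertion, known for phenols with 2-diazo-1,3-dicarbonyl compounds). Excess phenol at high concentration and slow addition of 7 favour the bimolecular insertion over reaction of the carbenoid with its own benzyl ethers.

Step 13
Reactants: 16 3-benzyl 1-tert-butyl 4-(benzyloxy)-2-{[1,6-bis(benzyloxy)-2-(2,2-dimethyl-4-oxo-4H-1,3-dioxin-6-yl)-3,5-dioxohexan-4-yl]oxy}-6-methylbenzene-1,3-dicarboxylate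
Product: 18 3-benzyl 1-tert-butyl 4-(benzyloxy)-2-({5,8-bis[(benzyloxy)methyl]-7-hydroxy-2,2-dimethyl-4-oxo-4H-1,3-benzodioxin-6-yl}oxy)-6-methylbenzene-1,3-dicarboxylate, via aldol adduct 17 (not isolated)
Conditions: Et3N, CH2Cl2, 0 °C to rt; dilute acid wash
Reagents that add atoms: none
Why: Et3N removes the gamma-proton between the dioxinone and the neighbouring ketone; the extended enolate attacks through the dioxinone alpha-carbon (C4') the terminal ketone carbon (C5') to give aldol adduct 17, which loses water by E1cB elimination and aromatises by enolisation of the remaining ketone. The closest known reaction is the amine-mediated aromatisation of 6-(2,4-dioxoalkyl)-1,3-dioxin-4-ones to acetonide-protected resorcylates; here the chain also carries an aryloxy group on the central carbon and a benzyloxymethyl group on the gamma-carbon. Ring B closes by a 6-(enolexo)-exo-trig aldol addition. No stereocentre is created that lasts: the three sp3 ring centres of 17 are erased on aromatisation. The step needs regioselectivity for this one carbon–carbon pairing, which the substrate secures because the carboxyl is locked in the dioxinone and no other pairing gives a six-membered ring that can aromatise; the central methine is the most acidic site but its enolate is unproductive and forms reversibly. It also needs the aldol to outpace loss of benzyloxide from the gamma-carbon: the anion is stabilised and benzyloxide is a poor leaving group, and the elimination should be reversible by re-addition of benzyl alcohol whereas aromatisation is not. Attack of the central enolate on the ring A esters is disfavoured by the mild base, by the bulk of the tert-butyl ester and because such a product would have no acidic hydrogen to drive it. The six substituents of ring B appear in the right order, with the C1' hydroxyl as the only free phenol.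

Step 14
Reactants: 18 3-benzyl 1-tert-butyl 4-(benzyloxy)-2-({5,8-bis[(benzyloxy)methyl]-7-hydroxy-2,2-dimethyl-4-oxo-4H-1,3-benzodioxin-6-yl}oxy)-6-methylbenzene-1,3-dicarboxylate
Product: 20 4-(benzyloxy)-3-[(benzyloxy)carbonyl]-2-({5,8-bis[(benzyloxy)methyl]-7-hydroxy-2,2-dimethyl-4-oxo-4H-1,3-benzodioxin-6-yl}oxy)-6-methylbenzoic acid, via bis-trimethylsilyl derivative 19 (not isolated)
Conditions: Me3SiOTf, 2,6-lutidine, CH2Cl2, 0 °C; then aq. citric acid/THF
Reagents that add atoms: none
Why: The silyl triflate silylates the ester carbonyl and the tert-butyl group leaves as isobutene (silyl triflate cleavage of a tert-butyl ester to a silyl ester); the phenol is silylated at the same time, which together with the lutidine buffer prevents ionisation of the neighbouring benzylic ether. Mild aqueous acid hydrolyses both silyl groups of 19; the benzyl ester, the benzyl ethers and the acylal-type acetonide should not be touched.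

Step 15
Reactants: 20 4-(benzyloxy)-3-[(benzyloxy)carbonyl]-2-({5,8-bis[(benzyloxy)methyl]-7-hydroxy-2,2-dimethyl-4-oxo-4H-1,3-benzodioxin-6-yl}oxy)-6-methylbenzoic acid
Product: 21 tetra-O-benzyl depsidone acetonide (seven-membered lactone between the C6 carboxyl of ring A and the C1' oxygen of ring B; ring A keeps OBn and CO2Bn, ring B keeps two CH2OBn groups and the fused 2,2-dimethyl-1,3-dioxin-4-one)
Conditions: EDC·HCl, DMAP, CH2Cl2, rt
Reagents that add atoms: none
Why: Carbodiimide activation of the only free carboxyl and attack by the only free phenol (Steglich-type lactonisation); the diaryl ether holds the two groups in place for seven-membered ring closure.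

Step 16
Reactants: 21 tetra-O-benzyl depsidone acetonide
Product: 23 conneotricone, via debenzylated benzodioxinone 22 (not isolated)
Conditions: BCl3, C6HMe5, CH2Cl2, −78 to 0 °C; then H2O/THF, rt
Reagents that add atoms: none
Why: BCl3 cleaves the aryl benzyl ether, the benzyl ester and the two alkyl benzyl ethers at the unhindered benzyl carbons, and pentamethylbenzene takes up the benzyl cations (Lewis acid debenzylation with a cation scavenger). The freed C5' hydroxymethyl group of 22 attacks the neighbouring dioxinone carbonyl (5-exo-trig transesterification), acetone is lost and the phthalide and the C3' phenol appear; the quench uses water, not an alcohol, so that the C2' hydroxymethyl group is not etherified.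

## Compound list

1 | 2,2,6-trimethyl-4H-1,3-dioxin-4-one | CC1=CC(=O)OC(C)(C)O1 | starting material
2 | 6-[2-(benzyloxy)ethyl]-2,2-dimethyl-4H-1,3-dioxin-4-one | CC1(C)OC(=O)C=C(CCOCc2ccccc2)O1 | intermediate
3 | 6-[1-(benzyloxy)-3-oxobutan-2-yl]-2,2-dimethyl-4H-1,3-dioxin-4-one (racemic, labile centre) | CC(=O)C(COCc1ccccc1)C1=CC(=O)OC(C)(C)O1 | intermediate
4 | benzyloxyacetyl chloride | O=C(Cl)COCc1ccccc1 | starting material
5 | 2-(benzyloxy)-N-methoxy-N-methylacetamide | CON(C)C(=O)COCc1ccccc1 | intermediate
6 | 6-[1,6-bis(benzyloxy)-3,5-dioxohexan-2-yl]-2,2-dimethyl-4H-1,3-dioxin-4-one (racemic, keto and enol forms) | CC1(C)OC(=O)C=C(C(COCc2ccccc2)C(=O)CC(=O)COCc2ccccc2)O1 | intermediate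
7 | 6-[1,6-bis(benzyloxy)-4-diazo-3,5-dioxohexan-2-yl]-2,2-dimethyl-4H-1,3-dioxin-4-one (racemic) | CC1(C)OC(=O)C=C(C(COCc2ccccc2)C(=O)C(=[N+]=[N-])C(=O)COCc2ccccc2)O1 | intermediate
8 | 2,4-dihydroxy-6-methylbenzaldehyde | Cc1cc(O)cc(O)c1C=O | starting material
9 | 4-(benzyloxy)-2-hydroxy-6-methylbenzaldehyde | Cc1cc(OCc2ccccc2)cc(O)c1C=O | intermediate
10 | 4-(benzyloxy)-2-hydroxy-6-methylbenzoic acid | Cc1cc(OCc2ccccc2)cc(O)c1C(=O)O | intermediate
11 | tert-butyl 4-(benzyloxy)-2-hydroxy-6-methylbenzoate | Cc1cc(OCc2ccccc2)cc(O)c1C(=O)OC(C)(C)C | intermediate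
12 | tert-butyl 4-(benzyloxy)-2-hydroxy-3-(hydroxymethyl)-6-methylbenzoate | Cc1cc(OCc2ccccc2)c(CO)c(O)c1C(=O)OC(C)(C)C | intermediate (not isolated)
13 | tert-butyl 4-(benzyloxy)-3-formyl-2-hydroxy-6-methylbenzoate | Cc1cc(OCc2ccccc2)c(C=O)c(O)c1C(=O)OC(C)(C)C | intermediate
14 | 6-(benzyloxy)-3-(tert-butoxycarbonyl)-2-hydroxy-4-methylbenzoic acid | Cc1cc(OCc2ccccc2)c(C(=O)O)c(O)c1C(=O)OC(C)(C)C | intermediate
15 | 3-benzyl 1-tert-butyl 4-(benzyloxy)-2-hydroxy-6-methylbenzene-1,3-dicarboxylate | Cc1cc(OCc2ccccc2)c(C(=O)OCc2ccccc2)c(O)c1C(=O)OC(C)(C)C | intermediate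
16 | 3-benzyl 1-tert-butyl 4-(benzyloxy)-2-{[1,6-bis(benzyloxy)-2-(2,2-dimethyl-4-oxo-4H-1,3-dioxin-6-yl)-3,5-dioxohexan-4-yl]oxy}-6-methylbenzene-1,3-dicarboxylate (mixture of diastereomers and enol forms) | CC1(C)OC(=O)C=C(C(COCc2ccccc2)C(=O)C(Oc2c(C(=O)OCc3ccccc3)c(OCc3ccccc3)cc(C)c2C(=O)OC(C)(C)C)C(=O)COCc2ccccc2)O1 | intermediate
17 | 3-benzyl 1-tert-butyl 4-(benzyloxy)-2-({5,8-bis[(benzyloxy)methyl]-5-hydroxy-2,2-dimethyl-4,7-dioxo-4a,5,6,7-tetrahydro-4H-1,3-benzodioxin-6-yl}oxy)-6-methylbenzene-1,3-dicarboxylate (mixture of diastereomers, centres not controlled) | CC1(C)OC(=O)C2C(=C(COCc3ccccc3)C(=O)C(Oc3c(C(=O)OCc4ccccc4)c(OCc4ccccc4)cc(C)c3C(=O)OC(C)(C)C)C2(O)COCc2ccccc2)O1 | intermediate (not isolated)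
18 | 3-benzyl 1-tert-butyl 4-(benzyloxy)-2-({5,8-bis[(benzyloxy)methyl]-7-hydroxy-2,2-dimethyl-4-oxo-4H-1,3-benzodioxin-6-yl}oxy)-6-methylbenzene-1,3-dicarboxylate | CC1(C)OC(=O)c2c(O1)c(COCc1ccccc1)c(O)c(Oc1c(C(=O)OCc3ccccc3)c(OCc3ccccc3)cc(C)c1C(=O)OC(C)(C)C)c2COCc1ccccc1 | intermediate
19 | 3-benzyl 1-trimethylsilyl 4-(benzyloxy)-2-({5,8-bis[(benzyloxy)methyl]-2,2-dimethyl-4-oxo-7-[(trimethylsilyl)oxy]-4H-1,3-benzodioxin-6-yl}oxy)-6-methylbenzene-1,3-dicarboxylate | CC1(C)OC(=O)c2c(O1)c(COCc1ccccc1)c(O[Si](C)(C)C)c(Oc1c(C(=O)OCc3ccccc3)c(OCc3ccccc3)cc(C)c1C(=O)O[Si](C)(C)C)c2COCc1ccccc1 | intermediate (not isolated)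
20 | 4-(benzyloxy)-3-[(benzyloxy)carbonyl]-2-({5,8-bis[(benzyloxy)methyl]-7-hydroxy-2,2-dimethyl-4-oxo-4H-1,3-benzodioxin-6-yl}oxy)-6-methylbenzoic acid | CC1(C)OC(=O)c2c(O1)c(COCc1ccccc1)c(O)c(Oc1c(C(=O)OCc3ccccc3)c(OCc3ccccc3)cc(C)c1C(=O)O)c2COCc1ccccc1 | intermediate
21 | tetra-O-benzyl depsidone acetonide: seven-membered lactone from the C6 carboxyl and the C1' oxygen of 20; ring A with OBn and CO2Bn; ring B with two CH2OBn groups and the fused 2,2-dimethyl-1,3-dioxin-4-one | Cc1cc(OCc2ccccc2)c(C(=O)OCc2ccccc2)c2c1C(=O)Oc1c(COCc3ccccc3)c3OC(C)(C)OC(=O)c3c(COCc3ccccc3)c1O2 | intermediate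
22 | debenzylated depsidone acetonide: 21 with all four benzyl groups replaced by hydrogen | Cc1cc(O)c(C(=O)O)c2c1C(=O)Oc1c(CO)c3OC(C)(C)OC(=O)c3c(CO)c1O2 | intermediate (not isolated)
23 | conneotricone | Cc1cc(O)c(C(=O)O)c2c1C(=O)Oc1c(CO)c(O)c3c(c1O2)COC3=O | target

## Step count and least certain steps

Total: 16 steps. Longest linear sequence: 11 steps (8 to 23, steps 6 to 16); the branch from 1 reaches 23 in 9 steps.

Step 13 (key step). What may go wrong: loss of benzyloxide from the gamma-carbanion before the aldol addition, slow addition to a ketone crowded by the aryloxy methine, or Claisen-type attack of the central enolate on the neighbouring benzyl ester. The first remedy within the step is added benzyl alcohol, because the elimination should be reversible. The fallback changes the approach: ring B is built without the C2' carbon, where gamma-elimination cannot occur and the ring closure is that of the parent substrate class, and C2' is added afterwards by ortho-formylation. It sets out from 1 (with 5 and 15) and returns to the route at 23. Acetylation of 1 (LiN(SiMe3)2, AcCl) would give 2,2-dimethyl-6-(2-oxopropyl)-4H-1,3-dioxin-4-one F1. Claisen condensation of its dianion with 5 would give 6-[5-(benzyloxy)-2,4-dioxopentyl]-2,2-dimethyl-4H-1,3-dioxin-4-one F2, and diazo transfer as in step 5 the diazo diketone F3. Rh2(OAc)4 with 15 would give the aryloxy diketone F4, and Et3N the ring B phenol with hydrogen at C2' F5. MgCl2, Et3N and paraformaldehyde would formylate the only free ring B position, ortho to the phenol, to give the salicylaldehyde F6. Me3SiOTf with 2,6-lutidine would free the acid F7, and EDC·HCl with DMAP would close the depsidone aldehyde F8. NaBH4 in THF buffered with AcOH at −20 °C would give the depsidone alcohol F9, which BCl3 with pentamethylbenzene, as in step 16, would convert into 23.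

Step 12. What may go wrong: capture of the carbenoid within the molecule, by C–H insertion next to the oxygen of the benzyloxyacetyl arm or by oxonium ylide formation at the other benzyl ether followed by benzyl shift, or Wolff rearrangement, each faster than insertion into a hindered, doubly hydrogen-bonded phenol. Fallback without a carbenoid: it sets out from 6 and 15 and returns at 16. Chlorination of 6 with N-chlorosuccinimide in CH2Cl2 would give 6-[1,6-bis(benzyloxy)-4-chloro-3,5-dioxohexan-2-yl]-2,2-dimethyl-4H-1,3-dioxin-4-one F10, and the caesium phenoxide of 15 (Cs2CO3, acetone, 0 °C) would displace chloride at the carbon between the two ketones to give 16; under the same base 16 may pass on directly to 18.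

Step 5. What may go wrong: base-induced ring closure of 6 to an arene without the aryloxy group before diazo transfer is complete, or azide transfer to the gamma-methine. Fallback that needs neither 6 nor a diazo compound: it sets out from 15 and 2 and returns at 16. Alkylation of 15 with 2-bromo-N-methoxy-N-methylacetamide (K2CO3, DMF) would give 3-benzyl 1-tert-butyl 4-(benzyloxy)-2-{2-[methoxy(methyl)amino]-2-oxoethoxy}-6-methylbenzene-1,3-dicarboxylate F11. The lithium enolate of 2 (LiN(SiMe3)2, −78 °C) would be acylated by it to give the aryloxy keto-dioxinone F12. The dianion of F12 (LiN(iPr)2, 2 equiv, −78 °C) would then be acylated by 5 at the aryloxy-bearing carbon to give 16; this last step must be kept cold so that the enolate does not close onto the ring A esters.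

Step 16. What may go wrong: ionisation at the ring B benzylic carbons instead of the unsubstituted benzyl carbons (benzylic chloride or ortho-quinone methide formation at C2'), ether formation on an alcoholic quench, incomplete phthalide closure, or opening of the seven-membered lactone. Fallback by hydrogenolysis instead of Lewis acid cleavage: it sets out from 21 and returns at 23. H2 over Pd/C in EtOAc/THF would remove the four benzyl groups to give 22, here isolated, and a trace of TsOH in THF would close the phthalide with loss of acetone; the reduction has to be stopped before the C2' benzylic C–O bond is cleaved. This fallback makes no new compound (F0).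

Step 1. What may go wrong: alkylation at the alpha-carbon or on oxygen instead of the gamma-carbon, or double alkylation. Fallback through a neutral silyl dienol ether: it sets out from 1 and returns at 2. LiN(iPr)2 and Me3SiCl would give [(2,2-dimethyl-6-methylidene-6H-1,3-dioxin-4-yl)oxy](trimethyl)silane F13, and ZnBr2-catalysed Mukaiyama-type alkylation with benzyl chloromethyl ether in CH2Cl2 would give 2 by reaction at the terminal carbon of the diene.

## Further compounds

F1 | step 13 | 2,2-dimethyl-6-(2-oxopropyl)-4H-1,3-dioxin-4-one | CC(=O)CC1=CC(=O)OC(C)(C)O1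
F2 | step 13 | 6-[5-(benzyloxy)-2,4-dioxopentyl]-2,2-dimethyl-4H-1,3-dioxin-4-one | CC1(C)OC(=O)C=C(CC(=O)CC(=O)COCc2ccccc2)O1
F3 | step 13 | 6-[5-(benzyloxy)-3-diazo-2,4-dioxopentyl]-2,2-dimethyl-4H-1,3-dioxin-4-one | CC1(C)OC(=O)C=C(CC(=O)C(=[N+]=[N-])C(=O)COCc2ccccc2)O1
F4 | step 13 | 3-benzyl 1-tert-butyl 4-(benzyloxy)-2-{[1-(benzyloxy)-5-(2,2-dimethyl-4-oxo-4H-1,3-dioxin-6-yl)-2,4-dioxopentan-3-yl]oxy}-6-methylbenzene-1,3-dicarboxylate | CC1(C)OC(=O)C=C(CC(=O)C(Oc2c(C(=O)OCc3ccccc3)c(OCc3ccccc3)cc(C)c2C(=O)OC(C)(C)C)C(=O)COCc2ccccc2)O1
F5 | step 13 | 3-benzyl 1-tert-butyl 4-(benzyloxy)-2-({5-[(benzyloxy)methyl]-7-hydroxy-2,2-dimethyl-4-oxo-4H-1,3-benzodioxin-6-yl}oxy)-6-methylbenzene-1,3-dicarboxylate | CC1(C)OC(=O)c2c(O1)cc(O)c(Oc1c(C(=O)OCc3ccccc3)c(OCc3ccccc3)cc(C)c1C(=O)OC(C)(C)C)c2COCc1ccccc1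
F6 | step 13 | 3-benzyl 1-tert-butyl 4-(benzyloxy)-2-({5-[(benzyloxy)methyl]-8-formyl-7-hydroxy-2,2-dimethyl-4-oxo-4H-1,3-benzodioxin-6-yl}oxy)-6-methylbenzene-1,3-dicarboxylate | CC1(C)OC(=O)c2c(O1)c(C=O)c(O)c(Oc1c(C(=O)OCc3ccccc3)c(OCc3ccccc3)cc(C)c1C(=O)OC(C)(C)C)c2COCc1ccccc1
F7 | step 13 | 4-(benzyloxy)-3-[(benzyloxy)carbonyl]-2-({5-[(benzyloxy)methyl]-8-formyl-7-hydroxy-2,2-dimethyl-4-oxo-4H-1,3-benzodioxin-6-yl}oxy)-6-methylbenzoic acid | CC1(C)OC(=O)c2c(O1)c(C=O)c(O)c(Oc1c(C(=O)OCc3ccccc3)c(OCc3ccccc3)cc(C)c1C(=O)O)c2COCc1ccccc1
F8 | step 13 | depsidone aldehyde: 21 with a formyl group in place of the C2' benzyloxymethyl group | Cc1cc(OCc2ccccc2)c(C(=O)OCc2ccccc2)c2c1C(=O)Oc1c(C=O)c3OC(C)(C)OC(=O)c3c(COCc3ccccc3)c1O2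
F9 | step 13 | depsidone alcohol: 21 with a free hydroxymethyl group at C2' | Cc1cc(OCc2ccccc2)c(C(=O)OCc2ccccc2)c2c1C(=O)Oc1c(CO)c3OC(C)(C)OC(=O)c3c(COCc3ccccc3)c1O2
F10 | step 12 | 6-[1,6-bis(benzyloxy)-4-chloro-3,5-dioxohexan-2-yl]-2,2-dimethyl-4H-1,3-dioxin-4-one | CC1(C)OC(=O)C=C(C(COCc2ccccc2)C(=O)C(Cl)C(=O)COCc2ccccc2)O1
F11 | step 5 | 3-benzyl 1-tert-butyl 4-(benzyloxy)-2-{2-[methoxy(methyl)amino]-2-oxoethoxy}-6-methylbenzene-1,3-dicarboxylate | CON(C)C(=O)COc1c(C(=O)OCc2ccccc2)c(OCc2ccccc2)cc(C)c1C(=O)OC(C)(C)C
F12 | step 5 | 3-benzyl 1-tert-butyl 4-(benzyloxy)-2-{[4-(benzyloxy)-3-(2,2-dimethyl-4-oxo-4H-1,3-dioxin-6-yl)-2-oxobutyl]oxy}-6-methylbenzene-1,3-dicarboxylate | CC1(C)OC(=O)C=C(C(COCc2ccccc2)C(=O)COc2c(C(=O)OCc3ccccc3)c(OCc3ccccc3)cc(C)c2C(=O)OC(C)(C)C)O1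
F0 | step 16 | none | none
F13 | step 1 | [(2,2-dimethyl-6-methylidene-6H-1,3-dioxin-4-yl)oxy](trimethyl)silane | C=C1C=C(O[Si](C)(C)C)OC(C)(C)O1
A1 | alternative 1 | 2-({7-(benzyloxy)-6-[(benzyloxy)methyl]-5-(methoxymethoxy)-1-oxo-1,3-dihydro-2-benzofuran-4-yl}oxy)-6-methoxy-4-methylbenzoic acid | COc1cc(C)cc(Oc2c(OCOC)c(COCc3ccccc3)c(OCc3ccccc3)c3c2COC3=O)c1C(=O)O
A2 | alternative 1 | 7-(benzyloxy)-6-[(benzyloxy)methyl]-4-hydroxy-5-(methoxymethoxy)-2-benzofuran-1(3H)-one | Oc1c(OCOC)c(COCc2ccccc2)c(OCc2ccccc2)c2c1COC2=O
A3 | alternative 1 | 3-methoxy-5-methyl-2-(trimethylsilyl)phenyl trifluoromethanesulfonate | COc1cc(C)cc(OS(=O)(=O)C(F)(F)F)c1[Si](C)(C)C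
A4 | alternative 2 | tetra-O-benzyl conneotricone | Cc1cc(OCc2ccccc2)c(C(=O)OCc2ccccc2)c2c1C(=O)Oc1c(COCc3ccccc3)c(OCc3ccccc3)c3c(c1O2)COC3=O
A5 | alternative 2 | benzyl 6-(benzyloxy)-3-bromo-2-{4-(benzyloxy)-3-[(benzyloxy)methyl]-2-hydroxy-6-(hydroxymethyl)-5-iodophenoxy}-4-methylbenzoate | Cc1cc(OCc2ccccc2)c(C(=O)OCc2ccccc2)c(Oc2c(O)c(COCc3ccccc3)c(OCc3ccccc3)c(I)c2CO)c1Br
A6 | alternative 3 | O-ethyl tri-O-benzyl conneotricone | Cc1cc(OCC)c(C(=O)OCc2ccccc2)c2c1C(=O)Oc1c(COCc3ccccc3)c(OCc3ccccc3)c3c(c1O2)COC3=O
A7 | alternative 3 | benzyl (ring B-fused 2-oxo-2,3-dihydro-1,5-benzodioxepin-4-ylidene)acetate, the seven-membered lactone C6'–O–C(=CHCO2Bn)–CH2–C(=O)–O–C1' on the phthalide ring B with OBn and CH2OBn, double-bond geometry not specified | O=C(OCc1ccccc1)C=C1CC(=O)Oc2c(COCc3ccccc3)c(OCc3ccccc3)c3C(=O)OCc3c2O1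
A8 | alternative 3 | 4-ethoxybut-3-yn-2-one | CCOC#CC(C)=O
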